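## The problem

The target joins three aromatic units through one sp3 carbon: a diarylmethine that carries a catechol ring, C8 of a (+)-catechin unit and C2 of a 4,6-dihydroxy-2,3-dihydrobenzofuran. Of its four stereocentres, flavan C2 (R) and C3 (S) are those of (+)-catechin and can be bought. The methine (R) and benzofuran C2 (S) are contiguous, but the first lies in an open chain and the flavan centres are too remote to control either of them reliably. A synthesis must therefore functionalise the flavan at C8 and not at C6, build the methine with three different carbon substituents in one absolute configuration, and set benzofuran C2 relative to it. Nine hydroxyl groups on four electron-rich rings make the free compound sensitive to air, base and acid. The doubly benzylic methine on the phloroglucinol-type ring A ionises easily, the benzylic flavan C2–O1 bond must survive the final hydrogenolysis, and a dihydrobenzofuran with a leaving group at C3 aromatises to the benzofuran with loss of the C2 stereocentre. The feature used here is that benzofuran O1 and the methine carbon are both bonded to benzofuran C2: the isomer with the methine on O1 is an ordinary aryl diarylmethyl ether, and a 1,2-shift of the diarylmethyl group from O1 to C2 converts one into the other. If C2 is at that moment a carbenoid carbon next to a C3 ketone, the same event closes the five-membered ring.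

## Retrosynthesis

**Deprotection and removal of the C3 oxygen (20 from 19 from 18).** The last disconnections are seven O–benzyl bonds and the benzylic C3–O bond (one hydrogenolysis) and two O–Si bonds (fluoride). Benzyl ethers are used on the whole lower half because they leave together with the C3 hydroxyl. The C3 oxygen is removed last, from triol 19, because free hydroxyls at C4 and C6 activate the benzylic C–O bond, as in the hydrogenolysis of flavan-3,4-diols to flavan-3-ols. The forward steps must avoid loss of water from 18 or 19 to the aromatic benzofuran.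

**Benzofuran C2 (18 from 17).** The C3–H bond is cut, leading back to ketone 17. In 17, C2 is alpha to the ketone and epimerises through the aromatic enol, so a reduction that selects one carbonyl face and one C2 epimer fixes C2 for good. A direct deoxygenation of the ketone would leave C2 to an uncontrolled equilibrium, which is why the detour through alcohol 18 is accepted.

**Key disconnection (17 from 14).** The C2–methine bond and the O1–C2 bond are cut together, giving diazo ketone 14, an open-chain aryl diarylmethyl ether. Cutting only C2–methine would demand alkylation of a benzofuranone enolate by a hindered diarylmethyl electrophile with no stereocontrol. Cutting C8–methine would demand a Friedel–Crafts reaction with a C6/C8 problem. The chosen cut turns a hindered C–C bond into a C–O bond that ordinary etherification can make, and removes the ring. The forward reaction must form the ylide at the right oxygen, shift to carbon rather than to the enolate oxygen, and retain configuration at the migrating carbon.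

**Diazo ketone (14 from 12).** The C=N2 unit is removed to give methyl ketone 12. Detrifluoroacetylative diazo transfer works on methyl ketones under basic conditions only, which suits the acid-labile ether.

**Ether bond (12 from 9 and 11).** The O–CH bond is cut to carbinol 9 and phenol 11. A Mitsunobu reaction joins them with inversion, so 9 must be (S). The activated carbinol can ionise, which is the weak link. An arylation of the alkoxide with a nitrile-activated fluoroarene would leave the carbinol C–O bond untouched, but would cost at least three more steps to reach the methyl ketone. The direct substitution is therefore kept, and its fidelity is checked at 12, whose methine epimer is a diastereomer and can be removed. Phenol 11 comes from 10 in one step; its silyl ethers serve as carbenoid-inert groups in the key step.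

**Carbinol (9 from 8 from 7 from 4 and 5).** The C8–CH bond is cut to an 8-metallated flavan and aldehyde 5. Bromide 4 defines C8 unambiguously, which a Friedel–Crafts approach would not. The addition gives both carbinol epimers 7; oxidation to ketone 8 and a reagent-controlled reduction convert them into single epimer 9.

**Flavan building block (4 from 3 from 2 from 1).** The C8–Br bond and five O–benzyl bonds are cut back to (+)-catechin 1. Both flavan stereocentres are carried unchanged through the whole route.

## Roads not taken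

**Alternative 1:** The cut is in the flavan: ring C is opened at C4–C3 and O1–C2. Forward, salicyl alcohol A1, which already holds the dihydrobenzofuran and the methine, would lose water to an ortho-quinone methide. This would add enol acetate A2 in a hetero-Diels–Alder reaction under a chiral phosphoric acid such as 3,3'-bis(2,4,6-triisopropylphenyl)-1,1'-binaphthyl-2,2'-diyl hydrogen phosphate, giving flavan A3.
- Merits: both ring C stereocentres form in one step, the (E)-alkene gives the trans relationship, and no bond is made at a hindered flavan C8.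
- Weak points: the two centres it creates are those that 1 supplies for nothing. A1 has a second free phenol para to the benzylic alcohol, so a para-quinone methide and self-condensation compete. Enol acetates are sluggish partners. The methine and benzofuran C2 must already be present in A1, so the hardest part of the target is left unsolved.
- Comparison: this road is better in that its key step does not depend on retention at an ionisable carbon. The chosen plan sets against it that it buys ring C and spends its key step on the bond that this road presupposes.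

**Alternative 2:** The cut is through the benzene ring of the benzofuran (C3a–C7a, C4–C5, C6–C7). Forward, diyne A4 and alkynylboronate A5 would cyclotrimerise under Cp*RuCl(cod) to arene A6, closing benzene and dihydrofuran rings together.
- Merits: benzofuran C2 is a carbinol carbon fixed before the ring exists and is never alpha to a carbonyl. There is no epimerisable centre and no C3 oxygen to remove, which is better than the chosen plan.
- Weak points: A4 contains two ynol ethers, and the tert-butoxyalkyne loses isobutene to a ketene on mild heating. The tether does not fix the orientation of A5 (boron at C6 or C5). C–B oxidation and acidic tert-butyl cleavage must follow on an acid-sensitive polyphenol ether. The carbinol and methine centres of A4 are again an unsolved acyclic pair.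
- Comparison: the chosen plan takes its oxygenated benzene ring ready-made from 10 and so needs no regiocontrol on that ring. It pays with the C3 ketone that has to be removed.

**Alternative 3:** The cut is at benzofuran C3a–C3 and C7a–O1. Forward, aryl iodide A7 and terminal epoxide A8 would react under Pd(OAc)2, tri(2-furyl)phosphine and a bridgehead-substituted norbornene (Catellani annulation) to give nona-benzyl ether A9.
- Merits: it is the most convergent road. C2 comes from the epoxide and cannot epimerise, only benzyl groups are used, and one hydrogenolysis reaches the target. After the key step it is shorter than the chosen plan by two steps.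
- Weak points: both ortho C–H bonds of A7 lie between the iodine and a benzyloxy group, the hindered pattern that is difficult in this chemistry. The secondary alkoxide that must close the C–O bond carries the very large diarylmethyl group. A8 needs the methine and the epoxide carbon as a defined acyclic pair, for which no short access is evident.
- Comparison: this road is better in endgame and convergence. The chosen plan sets against it that the C2–methine bond is made in the key step from simple partners, and that no C–H palladation at a doubly flanked position is needed.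

Key step: step 10

**Remarks on the chemistry (assumptions)**

- In names, "penta-O-benzylcatechin-8-yl" means (2R,3S)-3,5,7-tris(benzyloxy)-2-[3,4-bis(benzyloxy)phenyl]chroman-8-yl.
- In step 6 the coplanar 3,4-bis(benzyloxy)phenyl ring of ketone 8 is taken to act as the large group and the twisted, doubly ortho-substituted ring A as the small one. If the reduction follows the opposite sense, the (R)-oxazaborolidine is used and nothing else changes.
- Compound 17 is a pair of C2 epimers that interconvert through the enol. It is drawn without configuration at C2.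

## Route

Step 1
Reactants: 1 (+)-catechin
Product: 2 5,7,3',4'-tetra-O-benzyl-(+)-catechin
Conditions: BnBr (4.4 equiv), K2CO3, DMF, 0 °C to rt
Reagents that add atoms: benzyl bromide, BrCc1ccccc1
Why: Williamson etherification; K2CO3 deprotonates the four phenols but not the secondary alcohol, so only the phenolic oxygens should be benzylated and both stereocentres stay untouched.

Step 2
Reactants: 2 5,7,3',4'-tetra-O-benzyl-(+)-catechin
Product: 3 penta-O-benzyl-(+)-catechin [(2R,3S)-3,5,7-tris(benzyloxy)-2-[3,4-bis(benzyloxy)phenyl]chromane]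
Conditions: NaH, BnBr, Bu4NI (cat.), THF/DMF, 0 °C to rt
Reagents that add atoms: benzyl bromide, BrCc1ccccc1
Why: Williamson etherification of the sodium alkoxide of the 3-hydroxyl; a benzyl ether is chosen so that it leaves in the final hydrogenolysis and tolerates the aryllithium of step 4.

Step 3
Reactants: 3 penta-O-benzyl-(+)-catechin
Product: 4 8-bromo-penta-O-benzyl-(+)-catechin
Conditions: NBS (1.0 equiv), CH2Cl2, −78 to −20 °C, dark
Reagents that add atoms: N-bromosuccinimide, O=C1CCC(=O)N1Br
Why: Electrophilic aromatic bromination; ring A is the most electron-rich ring, and C8 of 5,7-di-O-benzylated flavan-3-ol ethers is known to react in preference to C6; one equivalent at low temperature should prevent dibromination.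

Step 4
Reactants: 4 8-bromo-penta-O-benzyl-(+)-catechin; 5 3,4-bis(benzyloxy)benzaldehyde
Product: 7 [3,4-bis(benzyloxy)phenyl](penta-O-benzylcatechin-8-yl)methanol as both carbinol epimers, via aryllithium 6 (not isolated)
Conditions: n-BuLi, THF, −78 °C; then 5, −78 to −40 °C; H2O
Reagents that add atoms: none
Why: Bromine–lithium exchange at −78 °C outruns deprotonation of the benzylic ether CH2 groups, and the aryllithium adds to the aldehyde (1,2-addition); the new carbinol centre is not controlled and is erased in step 5.

Step 5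
Reactants: 7 [3,4-bis(benzyloxy)phenyl](penta-O-benzylcatechin-8-yl)methanol (both carbinol epimers)
Product: 8 [3,4-bis(benzyloxy)phenyl](penta-O-benzylcatechin-8-yl)methanone
Conditions: MnO2 (activated, excess), CH2Cl2, rt
Reagents that add atoms: none
Why: Oxidation of a doubly benzylic alcohol by MnO2 under neutral conditions; no acid is present, so the easily ionised carbinol should not form ethers or dimers.

Step 6
Reactants: 8 [3,4-bis(benzyloxy)phenyl](penta-O-benzylcatechin-8-yl)methanone
Product: 9 (S)-[3,4-bis(benzyloxy)phenyl](penta-O-benzylcatechin-8-yl)methanol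
Conditions: (S)-1-methyl-3,3-diphenyltetrahydro-1H,3H-pyrrolo[1,2-c][1,3,2]oxazaborole (0.5 equiv), BH3·SMe2, THF, −20 °C to rt; then MeOH
Reagents that add atoms: none
Why: Corey–Bakshi–Shibata reduction; hydride is delivered inside the ketone–oxazaborolidine–borane complex to the face set by the difference between the coplanar aryl group and the twisted ring A, which with the (S)-catalyst should give the (S)-carbinol. The resident flavan centres are remote, so the reagent should control the new centre.

Step 7
Reactants: 10 2,4,6-trihydroxyacetophenone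
Product: 11 1-[2-hydroxy-4,6-bis(triisopropylsilyloxy)phenyl]ethanone
Conditions: TIPSCl (2.1 equiv), imidazole, DMF, 0 °C to rt
Reagents that add atoms: triisopropylsilyl chloride, CC(C)[Si](Cl)(C(C)C)C(C)C
Why: Silylation of phenols; the para hydroxyl and one ortho hydroxyl react, while the last ortho hydroxyl is held in a hydrogen bond to the carbonyl and shielded by the acetyl group, so the reaction should stop at the bis-silyl ether.

Step 8
Reactants: 9 (S)-[3,4-bis(benzyloxy)phenyl](penta-O-benzylcatechin-8-yl)methanol; 11 1-[2-hydroxy-4,6-bis(triisopropylsilyloxy)phenyl]ethanone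
Product: 12 1-{2-[(R)-[3,4-bis(benzyloxy)phenyl](penta-O-benzylcatechin-8-yl)methoxy]-4,6-bis(triisopropylsilyloxy)phenyl}ethanone
Conditions: PPh3, DIAD, toluene, −20 to 0 °C; chromatography on Et3N-washed silica
Reagents that add atoms: none
Why: Mitsunobu etherification; the chelated phenol is acidic enough to protonate the betaine, and displacement at the activated carbinol carbon with inversion should turn (S)-9 into the (R)-ether. Toluene and low temperature are chosen to keep any ion pair tight, and the methine epimer, a diastereomer, is removed at this stage if it forms.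

Step 9
Reactants: 12 1-{2-[(R)-[3,4-bis(benzyloxy)phenyl](penta-O-benzylcatechin-8-yl)methoxy]-4,6-bis(triisopropylsilyloxy)phenyl}ethanone
Product: 14 2-diazo-1-{2-[(R)-[3,4-bis(benzyloxy)phenyl](penta-O-benzylcatechin-8-yl)methoxy]-4,6-bis(triisopropylsilyloxy)phenyl}ethanone, via trifluoroacetyl ketone 13 (not isolated)
Conditions: LiN(SiMe3)2, THF, −78 °C; CF3CO2CH2CF3; aq. NH4Cl; then MsN3, Et3N, H2O (1 equiv), MeCN, rt
Reagents that add atoms: methanesulfonyl azide, CS(=O)(=O)N=[N+]=[N-]; 2,2,2-trifluoroethyl trifluoroacetate, O=C(OCC(F)(F)F)C(F)(F)F (its acyl group stays only in 13)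
Why: Detrifluoroacetylative (Regitz-type) diazo transfer; the lithium enolate of the methyl ketone is C-acylated, and the activated diketone 13 takes the diazo group from the sulfonyl azide and loses the trifluoroacetyl group. The sequence is basic throughout, which the acid-labile ether and the methine centre should tolerate.

Step 10
Reactants: 14 2-diazo-1-{2-[(R)-[3,4-bis(benzyloxy)phenyl](penta-O-benzylcatechin-8-yl)methoxy]-4,6-bis(triisopropylsilyloxy)phenyl}ethanone
Product: 17 2-[(R)-[3,4-bis(benzyloxy)phenyl](penta-O-benzylcatechin-8-yl)methyl]-4,6-bis(triisopropylsilyloxy)benzofuran-3(2H)-one (C2 epimers in equilibrium), via rhodium carbenoid 15 (not isolated), via oxonium ylide 16 (not isolated)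
Conditions: Rh2(OAc)4 (2 mol %), CH2Cl2, rt, slow addition of 14
Reagents that add atoms: none
Why: Rh2(OAc)4, a carboxylate dimer of divalent rhodium, takes up the diazo carbon of 14 with loss of nitrogen and gives the electrophilic carbenoid 15. A lone pair of the neighbouring diarylmethoxy oxygen adds to the carbenoid carbon; this closes the five-membered ring by O-to-C bond formation (O1–C2, with the Rh=C bond outside the new ring) and gives the cyclic oxonium ylide 16. The ylide breaks at its weakest bond, O1–CH, to a caged pair of a diarylmethyl radical and a benzofuranone-2-yl radical (or the corresponding ion pair), which recombines at carbon to form the C2–methine bond, a Stevens [1,2]-shift overall. The closest known reaction type is the rhodium- or copper-catalysed decomposition of ortho-alkoxy and ortho-benzyloxy alpha-diazo ketones, whose oxonium ylides rearrange by [1,2]- or [2,3]-shift to 2-substituted benzofuran-3(2H)-ones. The methine centre is controlled by retention inside the cage: both fragments are heavy and bulky, so recombination should outrun tumbling, but this is not established for a diarylmethyl group and is checked at 17, where an epimer would be a separable diastereomer. Benzofuran C2 is also formed here but not controlled, since it epimerises through the aromatic enol; it is set in step 11. The step needs selectivity for the diarylmethoxy oxygen over the other ortho oxygen, the arenes and the methine C–H bond: the triisopropylsilyl ether is bulky, a poor donor and carries no group that can migrate, and five-membered ylide closure should be faster than any insertion through a larger ring. Rh2(OAc)4 in a non-coordinating solvent is chosen because it favours the shift to carbon over the [1,4]-shift to the enolate oxygen.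

Step 11
Reactants: 17 2-[(R)-[3,4-bis(benzyloxy)phenyl](penta-O-benzylcatechin-8-yl)methyl]-4,6-bis(triisopropylsilyloxy)benzofuran-3(2H)-one (C2 epimers)
Product: 18 (2R,3R)-2-[(R)-[3,4-bis(benzyloxy)phenyl](penta-O-benzylcatechin-8-yl)methyl]-4,6-bis(triisopropylsilyloxy)-2,3-dihydrobenzofuran-3-ol
Conditions: RuCl[(S,S)-TsDPEN](p-cymene) (5 mol %), HCO2H/Et3N (2:5), EtOAc, 40 °C
Reagents that add atoms: none
Why: Noyori–Ikariya asymmetric transfer hydrogenation with dynamic kinetic resolution, known for alpha-substituted benzo-fused cyclic ketones. The catalyst selects the carbonyl face as for 1-indanone (giving 3R here), and of the two C2 epimers, which equilibrate under Et3N, the one with its substituent anti to the incoming hydride reacts faster, giving the cis (2R,3R) alcohol. Excess amine keeps the medium non-acidic so that the electron-rich benzylic alcohol should not lose water.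

Step 12
Reactants: 18 (2R,3R)-2-[(R)-[3,4-bis(benzyloxy)phenyl](penta-O-benzylcatechin-8-yl)methyl]-4,6-bis(triisopropylsilyloxy)-2,3-dihydrobenzofuran-3-ol
Product: 19 (2R,3R)-2-[(R)-[3,4-bis(benzyloxy)phenyl](penta-O-benzylcatechin-8-yl)methyl]-2,3-dihydrobenzofuran-3,4,6-triol
Conditions: Bu4NF, AcOH (1:1), THF, 0 °C; used without chromatography
Reagents that add atoms: none
Why: Fluoride cleavage of the two aryl silyl ethers; the acetic acid buffer keeps the phenols protonated, so that phenoxide-driven loss of the C3 hydroxyl should not occur; benzyl ethers are inert.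

Step 13
Reactants: 19 (2R,3R)-2-[(R)-[3,4-bis(benzyloxy)phenyl](penta-O-benzylcatechin-8-yl)methyl]-2,3-dihydrobenzofuran-3,4,6-triol
Product: 20 (2R,3S)-2-(3,4-dihydroxyphenyl)-8-{(R)-(3,4-dihydroxyphenyl)[(2S)-4,6-dihydroxy-2,3-dihydrobenzofuran-2-yl]methyl}chromane-3,5,7-triol (target)
Conditions: H2 (1 atm), Pd(OH)2/C, THF/MeOH, rt
Reagents that add atoms: none
Why: Hydrogenolysis of seven benzyl ethers and of the benzylic C3–O bond, which is activated by the free ortho and para hydroxyls as in the conversion of flavan-3,4-diols into flavan-3-ols. Benzofuran C2 is not benzylic and keeps its configuration; its descriptor changes from R to S only because the priorities change.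

## Compound list

1 | (+)-catechin, (2R,3S)-2-(3,4-dihydroxyphenyl)chromane-3,5,7-triol | Oc1cc(O)c2c(c1)O[C@H](c1ccc(O)c(O)c1)[C@@H](O)C2 | starting material
2 | 5,7,3',4'-tetra-O-benzyl-(+)-catechin, (2R,3S)-5,7-bis(benzyloxy)-2-[3,4-bis(benzyloxy)phenyl]chroman-3-ol | c5c(OCc4ccccc4)cc(OCc4ccccc4)c3c5O[C@H](c5ccc(OCc4ccccc4)c(OCc4ccccc4)c5)[C@@H](O)C3 | intermediate
3 | penta-O-benzyl-(+)-catechin, (2R,3S)-3,5,7-tris(benzyloxy)-2-[3,4-bis(benzyloxy)phenyl]chromane | c5c(OCc4ccccc4)cc(OCc4ccccc4)c3c5O[C@H](c5ccc(OCc4ccccc4)c(OCc4ccccc4)c5)[C@@H](OCc4ccccc4)C3 | intermediate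
4 | 8-bromo-penta-O-benzyl-(+)-catechin | Brc5c(OCc4ccccc4)cc(OCc4ccccc4)c3c5O[C@H](c5ccc(OCc4ccccc4)c(OCc4ccccc4)c5)[C@@H](OCc4ccccc4)C3 | intermediate
5 | 3,4-bis(benzyloxy)benzaldehyde | O=Cc1ccc(OCc2ccccc2)c(OCc2ccccc2)c1 | starting material
6 | 8-lithio-penta-O-benzyl-(+)-catechin | [Li]c5c(OCc4ccccc4)cc(OCc4ccccc4)c3c5O[C@H](c5ccc(OCc4ccccc4)c(OCc4ccccc4)c5)[C@@H](OCc4ccccc4)C3 | intermediate (not isolated)
7 | [3,4-bis(benzyloxy)phenyl](penta-O-benzylcatechin-8-yl)methanol, both epimers at the carbinol carbon | OC(c5ccc(OCc4ccccc4)c(OCc4ccccc4)c5)c5c(OCc4ccccc4)cc(OCc4ccccc4)c3c5O[C@H](c5ccc(OCc4ccccc4)c(OCc4ccccc4)c5)[C@@H](OCc4ccccc4)C3 | intermediate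
8 | [3,4-bis(benzyloxy)phenyl](penta-O-benzylcatechin-8-yl)methanone | O=C(c5ccc(OCc4ccccc4)c(OCc4ccccc4)c5)c5c(OCc4ccccc4)cc(OCc4ccccc4)c3c5O[C@H](c5ccc(OCc4ccccc4)c(OCc4ccccc4)c5)[C@@H](OCc4ccccc4)C3 | intermediate
9 | (S)-[3,4-bis(benzyloxy)phenyl](penta-O-benzylcatechin-8-yl)methanol | O[C@@H](c5ccc(OCc4ccccc4)c(OCc4ccccc4)c5)c5c(OCc4ccccc4)cc(OCc4ccccc4)c3c5O[C@H](c5ccc(OCc4ccccc4)c(OCc4ccccc4)c5)[C@@H](OCc4ccccc4)C3 | intermediate
10 | 2,4,6-trihydroxyacetophenone | CC(=O)c1c(O)cc(O)cc1O | starting material
11 | 1-[2-hydroxy-4,6-bis(triisopropylsilyloxy)phenyl]ethanone | CC(=O)c1c(O)cc(O[Si](C(C)C)(C(C)C)C(C)C)cc1O[Si](C(C)C)(C(C)C)C(C)C | intermediate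
12 | 1-{2-[(R)-[3,4-bis(benzyloxy)phenyl](penta-O-benzylcatechin-8-yl)methoxy]-4,6-bis(triisopropylsilyloxy)phenyl}ethanone | CC(=O)c1c(O[C@H](c5ccc(OCc4ccccc4)c(OCc4ccccc4)c5)c5c(OCc4ccccc4)cc(OCc4ccccc4)c3c5O[C@H](c5ccc(OCc4ccccc4)c(OCc4ccccc4)c5)[C@@H](OCc4ccccc4)C3)cc(O[Si](C(C)C)(C(C)C)C(C)C)cc1O[Si](C(C)C)(C(C)C)C(C)C | intermediate
13 | 4,4,4-trifluoro-1-{2-[(R)-[3,4-bis(benzyloxy)phenyl](penta-O-benzylcatechin-8-yl)methoxy]-4,6-bis(triisopropylsilyloxy)phenyl}butane-1,3-dione | O=C(CC(=O)C(F)(F)F)c1c(O[C@H](c5ccc(OCc4ccccc4)c(OCc4ccccc4)c5)c5c(OCc4ccccc4)cc(OCc4ccccc4)c3c5O[C@H](c5ccc(OCc4ccccc4)c(OCc4ccccc4)c5)[C@@H](OCc4ccccc4)C3)cc(O[Si](C(C)C)(C(C)C)C(C)C)cc1O[Si](C(C)C)(C(C)C)C(C)C | intermediate (not isolated)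
14 | 2-diazo-1-{2-[(R)-[3,4-bis(benzyloxy)phenyl](penta-O-benzylcatechin-8-yl)methoxy]-4,6-bis(triisopropylsilyloxy)phenyl}ethanone | [N-]=[N+]=CC(=O)c1c(O[C@H](c5ccc(OCc4ccccc4)c(OCc4ccccc4)c5)c5c(OCc4ccccc4)cc(OCc4ccccc4)c3c5O[C@H](c5ccc(OCc4ccccc4)c(OCc4ccccc4)c5)[C@@H](OCc4ccccc4)C3)cc(O[Si](C(C)C)(C(C)C)C(C)C)cc1O[Si](C(C)C)(C(C)C)C(C)C | intermediate
15 | rhodium carbenoid of 14 (diazo group replaced by the Rh2(OAc)4 unit, written [Rh]) | O=C(C=[Rh])c1c(O[C@H](c5ccc(OCc4ccccc4)c(OCc4ccccc4)c5)c5c(OCc4ccccc4)cc(OCc4ccccc4)c3c5O[C@H](c5ccc(OCc4ccccc4)c(OCc4ccccc4)c5)[C@@H](OCc4ccccc4)C3)cc(O[Si](C(C)C)(C(C)C)C(C)C)cc1O[Si](C(C)C)(C(C)C)C(C)C | intermediate (not isolated)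
16 | cyclic oxonium ylide, 1-[(R)-diarylmethyl]-3-oxo-4,6-bis(triisopropylsilyloxy)-2,3-dihydrobenzofuran-1-ium-2-ide | O=C1[CH-][O+]([C@H](c5ccc(OCc4ccccc4)c(OCc4ccccc4)c5)c5c(OCc4ccccc4)cc(OCc4ccccc4)c3c5O[C@H](c5ccc(OCc4ccccc4)c(OCc4ccccc4)c5)[C@@H](OCc4ccccc4)C3)c2cc(O[Si](C(C)C)(C(C)C)C(C)C)cc(O[Si](C(C)C)(C(C)C)C(C)C)c12 | intermediate (not isolated)
17 | 2-[(R)-[3,4-bis(benzyloxy)phenyl](penta-O-benzylcatechin-8-yl)methyl]-4,6-bis(triisopropylsilyloxy)benzofuran-3(2H)-one, C2 epimers in equilibrium | CC(C)[Si](C(C)C)(C(C)C)Oc1cc(O[Si](C(C)C)(C(C)C)C(C)C)c2c(c1)OC([C@H](c1ccc(OCc4ccccc4)c(OCc4ccccc4)c1)c1c(OCc4ccccc4)cc(OCc4ccccc4)c3c1O[C@H](c1ccc(OCc4ccccc4)c(OCc4ccccc4)c1)[C@@H](OCc4ccccc4)C3)C2=O | intermediate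
18 | (2R,3R)-2-[(R)-[3,4-bis(benzyloxy)phenyl](penta-O-benzylcatechin-8-yl)methyl]-4,6-bis(triisopropylsilyloxy)-2,3-dihydrobenzofuran-3-ol | CC(C)[Si](C(C)C)(C(C)C)Oc1cc(O[Si](C(C)C)(C(C)C)C(C)C)c2c(c1)O[C@H]([C@H](c1ccc(OCc4ccccc4)c(OCc4ccccc4)c1)c1c(OCc4ccccc4)cc(OCc4ccccc4)c3c1O[C@H](c1ccc(OCc4ccccc4)c(OCc4ccccc4)c1)[C@@H](OCc4ccccc4)C3)[C@@H]2O | intermediate
19 | (2R,3R)-2-[(R)-[3,4-bis(benzyloxy)phenyl](penta-O-benzylcatechin-8-yl)methyl]-2,3-dihydrobenzofuran-3,4,6-triol | Oc1cc(O)c2c(c1)O[C@H]([C@H](c1ccc(OCc4ccccc4)c(OCc4ccccc4)c1)c1c(OCc4ccccc4)cc(OCc4ccccc4)c3c1O[C@H](c1ccc(OCc4ccccc4)c(OCc4ccccc4)c1)[C@@H](OCc4ccccc4)C3)[C@@H]2O | intermediate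
20 | (2R,3S)-2-(3,4-dihydroxyphenyl)-8-{(R)-(3,4-dihydroxyphenyl)[(2S)-4,6-dihydroxy-2,3-dihydrobenzofuran-2-yl]methyl}chromane-3,5,7-triol | Oc1cc(O)c2c(c1)O[C@H]([C@H](c1ccc(O)c(O)c1)c1c(O)cc(O)c3c1O[C@H](c1ccc(O)c(O)c1)[C@@H](O)C3)C2 | target

## Step count and least certain steps

Total step count: 13. Longest linear sequence: 12 steps (steps 1 to 6 and 8 to 13); step 7 is a one-step side branch.

**Step 10 (key step).** The most likely failure is loss of configuration at the migrating carbon, because the diarylmethyl fragment is stabilised enough to leave the cage or pass through a loose ion pair before it recombines. Also possible are recombination at the enolate oxygen ([1,4]-shift) and interception of the carbenoid by an arene or the methine C–H bond before the ylide forms. The fallback makes the same C2–methine bond between two separate partners. 4,6-Dihydroxybenzofuran-3(2H)-one F1 is silylated (TIPSCl, imidazole) to 4,6-bis(triisopropylsilyloxy)benzofuran-3(2H)-one F2 and converted (Me3SiOTf, Et3N) into the enol silyl ether 3-(trimethylsilyloxy)-4,6-bis(triisopropylsilyloxy)benzofuran F3. Carbinol 7 (steps 5 and 6 are then not needed) is ionised by catalytic Me3SiOTf at −78 °C in the presence of F3, and the diarylmethyl cation is captured at C2, a Mukaiyama-type SN1 alkylation. This should give 17 together with the (S)-methine epimer of 17 F4; the two are diastereomers and are separated, and the route is rejoined at 17. The price is that the methine is no longer controlled.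

**Step 8.** The activated carbinol may ionise before the phenoxide attacks, which erodes the configuration; the cation may also attack a ring carbon of the phenoxide, and the product ether may be cleaved on acidic supports. The fallback gives up the configurational relay. Steps 5 and 6 are omitted, the epimer mixture 7 is etherified with 11 under the conditions of step 8, which for an ionising carbinol amounts to kinetic capture of the ion pair at oxygen, and 12 is separated from the (S)-methine epimer of 12 F5 by chromatography on amine-washed silica or preparative HPLC. The route is rejoined at 12, two steps shorter but with at most half of the material usable.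

**Step 11.** Hydride transfer may be slow, because the ketone is deactivated by three oxygen donors and flanked by a triisopropylsilyloxy group. The catalyst may be mismatched with the fixed methine centre and select poorly between the C2 epimers, and 18 may lose water to the benzofuran. The fallback accepts the benzofuran and creates C2 by hydrogenation. From 17, NaBH4 in THF/MeOH gives the 3-hydroxy compound as a mixture of isomers F6, which catalytic pyridinium p-toluenesulfonate dehydrates to 2-[(R)-diarylmethyl]-4,6-bis(triisopropylsilyloxy)benzofuran F7. Face-selective hydrogenation of the furan double bond follows, with Ru(cod)(2-methylallyl)2, KOtBu and the carbene precursor 1,3-bis[1-(1-naphthyl)ethyl]-4,5-dihydroimidazolium tetrafluoroborate (antipode chosen for 2S). This should give the (2S)-dihydrobenzofuran F8; hydrogenolysis over Pd(OH)2/C gives the 4,6-bis(triisopropylsilyl) ether of 20 F9, and Et3N·3HF in THF frees the last two phenols. The route is rejoined at 20.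

**Step 12 (with step 13).** Once the ortho and para phenols are free, the C3 hydroxyl may be expelled through a quinone methide, followed by aromatisation to the benzofuran, which erases C2; in step 13 the C3–O bond may also resist hydrogenolysis. The fallback removes the C3 oxygen while the ring oxygens are still silylated. From 18, acetylation (Ac2O, 4-(dimethylamino)pyridine, pyridine) gives the 3-O-acetate of 18 F10. Hydrogenolysis over Pd(OH)2/C in EtOAc/MeOH cleaves the benzylic acetate and the seven benzyl ethers to give F9, and Et3N·3HF then gives 20, where the route is rejoined.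

## Further compounds

F1 | step 10 | 4,6-dihydroxybenzofuran-3(2H)-one | O=C1COc2cc(O)cc(O)c12
F2 | step 10 | 4,6-bis(triisopropylsilyloxy)benzofuran-3(2H)-one | O=C1COc2cc(O[Si](C(C)C)(C(C)C)C(C)C)cc(O[Si](C(C)C)(C(C)C)C(C)C)c12
F3 | step 10 | 3-(trimethylsilyloxy)-4,6-bis(triisopropylsilyloxy)benzofuran | C[Si](C)(C)Oc1coc2cc(O[Si](C(C)C)(C(C)C)C(C)C)cc(O[Si](C(C)C)(C(C)C)C(C)C)c12
F4 | step 10 | (S)-methine epimer of 17 | CC(C)[Si](C(C)C)(C(C)C)Oc1cc(O[Si](C(C)C)(C(C)C)C(C)C)c2c(c1)OC([C@@H](c1ccc(OCc4ccccc4)c(OCc4ccccc4)c1)c1c(OCc4ccccc4)cc(OCc4ccccc4)c3c1O[C@H](c1ccc(OCc4ccccc4)c(OCc4ccccc4)c1)[C@@H](OCc4ccccc4)C3)C2=O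
F5 | step 8 | (S)-methine epimer of 12 | CC(=O)c1c(O[C@@H](c5ccc(OCc4ccccc4)c(OCc4ccccc4)c5)c5c(OCc4ccccc4)cc(OCc4ccccc4)c3c5O[C@H](c5ccc(OCc4ccccc4)c(OCc4ccccc4)c5)[C@@H](OCc4ccccc4)C3)cc(O[Si](C(C)C)(C(C)C)C(C)C)cc1O[Si](C(C)C)(C(C)C)C(C)C
F6 | step 11 | 3-hydroxy compound from 17, mixture of C2 and C3 isomers | CC(C)[Si](C(C)C)(C(C)C)Oc1cc(O[Si](C(C)C)(C(C)C)C(C)C)c2c(c1)OC([C@H](c1ccc(OCc4ccccc4)c(OCc4ccccc4)c1)c1c(OCc4ccccc4)cc(OCc4ccccc4)c3c1O[C@H](c1ccc(OCc4ccccc4)c(OCc4ccccc4)c1)[C@@H](OCc4ccccc4)C3)C2O
F7 | step 11 | 2-[(R)-[3,4-bis(benzyloxy)phenyl](penta-O-benzylcatechin-8-yl)methyl]-4,6-bis(triisopropylsilyloxy)benzofuran | CC(C)[Si](C(C)C)(C(C)C)Oc1cc(O[Si](C(C)C)(C(C)C)C(C)C)c2cc(oc2c1)[C@H](c1ccc(OCc4ccccc4)c(OCc4ccccc4)c1)c1c(OCc4ccccc4)cc(OCc4ccccc4)c3c1O[C@H](c1ccc(OCc4ccccc4)c(OCc4ccccc4)c1)[C@@H](OCc4ccccc4)C3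
F8 | step 11 | (2S)-2-[(R)-[3,4-bis(benzyloxy)phenyl](penta-O-benzylcatechin-8-yl)methyl]-4,6-bis(triisopropylsilyloxy)-2,3-dihydrobenzofuran | CC(C)[Si](C(C)C)(C(C)C)Oc1cc(O[Si](C(C)C)(C(C)C)C(C)C)c2c(c1)O[C@H]([C@H](c1ccc(OCc4ccccc4)c(OCc4ccccc4)c1)c1c(OCc4ccccc4)cc(OCc4ccccc4)c3c1O[C@H](c1ccc(OCc4ccccc4)c(OCc4ccccc4)c1)[C@@H](OCc4ccccc4)C3)C2
F9 | step 11 | 4,6-bis(triisopropylsilyl) ether of 20 | CC(C)[Si](C(C)C)(C(C)C)Oc1cc(O[Si](C(C)C)(C(C)C)C(C)C)c2c(c1)O[C@H]([C@H](c1ccc(O)c(O)c1)c1c(O)cc(O)c3c1O[C@H](c1ccc(O)c(O)c1)[C@@H](O)C3)C2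
F10 | step 12 | 3-O-acetate of 18 | CC(C)[Si](C(C)C)(C(C)C)Oc1cc(O[Si](C(C)C)(C(C)C)C(C)C)c2c(c1)O[C@H]([C@H](c1ccc(OCc4ccccc4)c(OCc4ccccc4)c1)c1c(OCc4ccccc4)cc(OCc4ccccc4)c3c1O[C@H](c1ccc(OCc4ccccc4)c(OCc4ccccc4)c1)[C@@H](OCc4ccccc4)C3)[C@@H]2OC(C)=O
A1 | alternative 1 | ring A salicyl alcohol carrying the 4,6-bis(benzyloxy)dihydrobenzofuran and the methine | c4ccccc4COc1cc(OCc4ccccc4)c2c(c1)O[C@H]([C@H](c1ccc(OCc4ccccc4)c(OCc4ccccc4)c1)c1c(O)cc(OCc4ccccc4)c(CO)c1O)C2
A2 | alternative 1 | (E)-2-[3,4-bis(benzyloxy)phenyl]vinyl acetate | CC(=O)O/C=C/c1ccc(OCc2ccccc2)c(OCc2ccccc2)c1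
A3 | alternative 1 | hepta-O-benzyl ether 3-O-acetate of the target with free flavan C7 hydroxyl | c4ccccc4COc1cc(OCc4ccccc4)c2c(c1)O[C@H]([C@H](c1ccc(OCc4ccccc4)c(OCc4ccccc4)c1)c1c(O)cc(OCc4ccccc4)c3c1O[C@H](c1ccc(OCc4ccccc4)c(OCc4ccccc4)c1)[C@@H](OC(C)=O)C3)C2
A4 | alternative 2 | diyne: ethynyl ether of the secondary carbinol whose chain ends in a tert-butoxyalkyne | C#CO[C@H]([C@H](c1ccc(OCc4ccccc4)c(OCc4ccccc4)c1)c1c(OCc4ccccc4)cc(OCc4ccccc4)c3c1O[C@H](c1ccc(OCc4ccccc4)c(OCc4ccccc4)c1)[C@@H](OCc4ccccc4)C3)CC#COC(C)(C)C
A5 | alternative 2 | 2-ethynyl-4,4,5,5-tetramethyl-1,3,2-dioxaborolane | C#CB1OC(C)(C)C(C)(C)O1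
A6 | alternative 2 | 4-tert-butoxy-6-(pinacolboryl)-2,3-dihydrobenzofuran with the benzylated lower half | CC1(C)OB(OC1(C)C)c1cc(OC(C)(C)C)c2c(c1)O[C@H]([C@H](c1ccc(OCc4ccccc4)c(OCc4ccccc4)c1)c1c(OCc4ccccc4)cc(OCc4ccccc4)c3c1O[C@H](c1ccc(OCc4ccccc4)c(OCc4ccccc4)c1)[C@@H](OCc4ccccc4)C3)C2
A7 | alternative 3 | 1,3-bis(benzyloxy)-5-iodobenzene | Ic1cc(OCc2ccccc2)cc(OCc2ccccc2)c1
A8 | alternative 3 | terminal epoxide carrying the diarylmethine and the benzylated catechin unit | O1C[C@H]1[C@H](c1ccc(OCc4ccccc4)c(OCc4ccccc4)c1)c1c(OCc4ccccc4)cc(OCc4ccccc4)c3c1O[C@H](c1ccc(OCc4ccccc4)c(OCc4ccccc4)c1)[C@@H](OCc4ccccc4)C3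
A9 | alternative 3 | nona-O-benzyl ether of the target | c4ccccc4COc1cc(OCc4ccccc4)c2c(c1)O[C@H]([C@H](c1ccc(OCc4ccccc4)c(OCc4ccccc4)c1)c1c(OCc4ccccc4)cc(OCc4ccccc4)c3c1O[C@H](c1ccc(OCc4ccccc4)c(OCc4ccccc4)c1)[C@@H](OCc4ccccc4)C3)C2
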